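Retrosynthesis: the target is an achiral depside, cut first at the aryl ester C(=O)–O bond between ring A (2,4-dihydroxy-6-(2-oxononyl)benzoyl) and ring B (2-heptyl-4-hydroxy-6-methoxybenzoic acid).
Ring B has heptyl on C6, carboxyl on C1 and methoxy on C2, three contiguous ring carbons; this is the footprint of a carbon nucleophile and an electrophile adding across a 3-methoxybenzyne, so the C6–heptyl and C1–CO2H bonds are cut together, back to a 3-fluoro-5-methoxyphenyl silyl ether, heptyllithium and CO2.
Ring A is cut at its C1–CO2H bond (aryl bromide, lithium exchange, CO2) and at the C(=O)–heptyl bond of the side chain (Weinreb amide from (3,5-dihydroxyphenyl)acetic acid plus a heptyl Grignard reagent).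
Forward: both benzene rings are bought and no ring is formed; the ring B phenol takes four steps (plus one to prepare heptyllithium), the ring A acid six, and the two are joined by O-acylation, followed by ketone unmasking and hydrogenolysis.
Stereochemistry: there is no stereocentre; the only selectivity issues are regiochemical (lithiation site and direction of aryne addition in ring B, bromination site in ring A).

Key step: step 3

Assumption: the target is treated as the open-chain keto acid; the side-chain ketone is kept masked until the ester bond exists, because a free 2-(2-oxoalkyl)benzoic acid would close to an isocoumarin on activation.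

Step 1
Reactants: 1 3-fluoro-5-methoxyphenol
Product: 2 (3-fluoro-5-methoxyphenoxy)tri(propan-2-yl)silane
Conditions: TIPSCl, imidazole, DMF, rt
Reagents that add atoms: chlorotri(propan-2-yl)silane (TIPSCl), CC(C)[Si](Cl)(C(C)C)C(C)C
Why: Imidazole-promoted O-silylation of a phenol is routine, and the bulky tri(propan-2-yl)silyl ether is chosen because it resists alkyllithiums and shields the two ring positions beside it from metalation.

Step 2
Reactants: 3 1-chloroheptane
Product: 4 heptyllithium (titrated hexane solution)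
Conditions: Li (dispersion with about 1% Na, 2.2 equiv), hexane, 50 °C, argon; filtered and titrated
Reagents that add atoms: lithium metal, [Li]
Why: Direct reductive lithiation of a primary alkyl chloride in a hydrocarbon is the standard preparation of n-alkyllithiums, and the chloride rather than the bromide keeps Wurtz coupling low.

Step 3
Reactants: 2 (3-fluoro-5-methoxyphenoxy)tri(propan-2-yl)silane, 4 heptyllithium, 5 carbon dioxide
Product: 10 2-heptyl-6-methoxy-4-{[tri(propan-2-yl)silyl]oxy}benzoic acid, via 2-lithio aryl fluoride 6 (not isolated), via methoxy silyloxy benzyne 7 (not isolated), via heptylated aryllithium 8 (not isolated), via lithium benzoate 9 (not isolated)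
Conditions: 4 (3.0 equiv), THF–hexane, −78 °C, then slowly to −20 °C; CO2 (dried gas, excess), −78 °C to rt; cold 1 M HCl
Reagents that add atoms: none
Why: Heptyllithium removes the ring proton flanked by fluorine and methoxy (directed ortho-metalation at the most acidic site, lithium held by the methoxy oxygen) to give 6, which loses LiF on warming to the aryne 7 whose strained bond lies next to the methoxy-bearing carbon. A second heptyllithium adds to 7 at the carbon remote from methoxy, forming the C–heptyl bond, because the carbanion then develops in the in-plane orbital on the carbon beside the electron-withdrawing, lithium-chelating oxygen; the aryllithium 8 is then carboxylated by CO2, forming the C–CO2H bond, to give 9 and, after acidification, 10. The closest known reaction type is the aryne three-component coupling in which a 3-haloanisole, an alkyllithium and carbon dioxide give a 6-alkyl-2-methoxybenzoic acid. No ring is closed and no stereocentre is created. Two regioselectivities are needed, the site of lithiation and the direction of addition, and the substrate should secure both: fluorine and methoxy cooperate on one C–H while the bulky, poorly coordinating silyl ether shields its own neighbours, and the methoxy group polarises the aryne. An excess of heptyllithium present while the aryne forms should keep 6 and 8 from adding to 7, and lithium never sits ortho to the silyloxy group, so no oxygen-to-carbon silyl shift is possible.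

Step 4
Reactants: 10 2-heptyl-6-methoxy-4-{[tri(propan-2-yl)silyl]oxy}benzoic acid
Product: 11 benzyl 2-heptyl-6-methoxy-4-{[tri(propan-2-yl)silyl]oxy}benzoate
Conditions: BnBr, KHCO3, DMF, rt
Reagents that add atoms: benzyl bromide, BrCc1ccccc1
Why: SN2 O-alkylation of the carboxylate avoids acyl substitution at a 2,6-disubstituted benzoic acid, and hydrogen carbonate is too weak a base to cleave the aryl silyl ether.

Step 5
Reactants: 11 benzyl 2-heptyl-6-methoxy-4-{[tri(propan-2-yl)silyl]oxy}benzoate
Product: 12 benzyl 2-heptyl-4-hydroxy-6-methoxybenzoate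
Conditions: Bu4NF, AcOH, THF, 0 °C
Reagents that add atoms: none
Why: Fluoride-mediated desilylation, driven by the strong Si–F bond, frees the phenol, and the acetic acid buffer protonates the phenoxide so that the benzyl ester is left alone.

Step 6
Reactants: 13 (3,5-dihydroxyphenyl)acetic acid
Product: 14 benzyl [3,5-bis(benzyloxy)phenyl]acetate
Conditions: BnBr (3.3 equiv), K2CO3, DMF, 60 °C
Reagents that add atoms: benzyl bromide, BrCc1ccccc1
Why: Williamson etherification of both phenols together with alkylation of the carboxylate gives the tris-benzylated compound in one operation, since carbonate does not deprotonate the benzylic ester position.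

Step 7
Reactants: 14 benzyl [3,5-bis(benzyloxy)phenyl]acetate
Product: 15 benzyl [3,5-bis(benzyloxy)-2-bromophenyl]acetate
Conditions: NBS (1.0 equiv), MeCN, 0 °C
Reagents that add atoms: N-bromosuccinimide, O=C1CCC(=O)N1Br
Why: Electrophilic aromatic bromination of a 3,5-dialkoxyphenyl ring should go to the position ortho to the CH2 group and para to one benzyloxy group, which is less crowded than the position between the two benzyloxy groups.

Step 8
Reactants: 15 benzyl [3,5-bis(benzyloxy)-2-bromophenyl]acetate
Product: 16 2-[3,5-bis(benzyloxy)-2-bromophenyl]-N-methoxy-N-methylacetamide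
Conditions: MeNH(OMe)·HCl, i-PrMgCl, THF, −20 °C
Reagents that add atoms: N,O-dimethylhydroxylamine hydrochloride, CNOC.Cl
Why: Weinreb amide formation by aminolysis of the ester with the chloromagnesium amide made in the flask is standard, and the electron-rich aryl bromide should not undergo bromine–magnesium exchange at this temperature.

Step 9
Reactants: 16 2-[3,5-bis(benzyloxy)-2-bromophenyl]-N-methoxy-N-methylacetamide
Product: 18 1-[3,5-bis(benzyloxy)-2-bromophenyl]nonan-2-one, via bromomagnesium tetrahedral adduct 17 (not isolated)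
Conditions: n-C7H15MgBr (1.5 equiv), THF, 0 °C; cold 1 M HCl
Reagents that add atoms: heptylmagnesium bromide, CCCCCCC[Mg]Br
Why: In this Weinreb ketone synthesis the Grignard reagent adds once to give the chelated adduct 17, which collapses to the ketone only on acidic work-up, while the aryl bromide is inert to the Grignard reagent.

Step 10
Reactants: 18 1-[3,5-bis(benzyloxy)-2-bromophenyl]nonan-2-one
Product: 19 2-{[3,5-bis(benzyloxy)-2-bromophenyl]methyl}-2-heptyl-1,3-dioxolane
Conditions: ethylene glycol, p-toluenesulfonic acid monohydrate (cat.), toluene, reflux, Dean–Stark trap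
Reagents that add atoms: ethane-1,2-diol, OCCO
Why: Acid-catalysed ketalisation with azeotropic removal of water masks the ketone as a 1,3-dioxolane, which is needed for the organolithium step and for the later activation of the acid.

Step 11
Reactants: 19 2-{[3,5-bis(benzyloxy)-2-bromophenyl]methyl}-2-heptyl-1,3-dioxolane, 5 carbon dioxide
Product: 22 2,4-bis(benzyloxy)-6-[(2-heptyl-1,3-dioxolan-2-yl)methyl]benzoic acid, via aryllithium 20 (not isolated), via lithium benzoate 21 (not isolated)
Conditions: n-BuLi (1.1 equiv), THF, −78 °C; CO2 (dried gas), −78 to 0 °C; cold dilute HCl to pH 4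
Reagents that add atoms: none
Why: Bromine–lithium exchange at −78 °C is faster than any deprotonation, and carboxylation of the aryllithium gives the benzoic acid while the ketal and benzyl ethers are inert, the work-up being kept cold and only weakly acidic to preserve the ketal.

Step 12
Reactants: 22 2,4-bis(benzyloxy)-6-[(2-heptyl-1,3-dioxolan-2-yl)methyl]benzoic acid, 12 benzyl 2-heptyl-4-hydroxy-6-methoxybenzoate
Product: 24 benzyl 4-({2,4-bis(benzyloxy)-6-[(2-heptyl-1,3-dioxolan-2-yl)methyl]benzoyl}oxy)-2-heptyl-6-methoxybenzoate, via acyl chloride 23 (not isolated)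
Conditions: 1-chloro-N,N,2-trimethylprop-1-en-1-amine, CH2Cl2, 0 °C to rt; then 12, Et3N, 4-(dimethylamino)pyridine (cat.), 0 °C to rt
Reagents that add atoms: none
Why: The chloroenamine converts the acid into its chloride without releasing HCl, so the ketal survives, and the amine-catalysed O-acylation of the phenol (nucleophilic acyl substitution, the usual depside ester formation) should tolerate the 2,6-disubstituted acyl chloride.

Step 13
Reactants: 24 benzyl 4-({2,4-bis(benzyloxy)-6-[(2-heptyl-1,3-dioxolan-2-yl)methyl]benzoyl}oxy)-2-heptyl-6-methoxybenzoate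
Product: 25 benzyl 4-{[2,4-bis(benzyloxy)-6-(2-oxononyl)benzoyl]oxy}-2-heptyl-6-methoxybenzoate
Conditions: 1 M aq. HCl–THF (1:3), rt
Reagents that add atoms: water, O
Why: Acid-catalysed hydrolysis of the dioxolane should release the dialkyl ketone at room temperature, conditions under which benzyl ethers, the benzyl ester and the aryl ester are stable.

Step 14
Reactants: 25 benzyl 4-{[2,4-bis(benzyloxy)-6-(2-oxononyl)benzoyl]oxy}-2-heptyl-6-methoxybenzoate
Product: 26 4-{[2,4-dihydroxy-6-(2-oxononyl)benzoyl]oxy}-2-heptyl-6-methoxybenzoic acid (CNP0406321.0)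
Conditions: H2 (1 atm), 10% Pd/C, EtOAc, rt
Reagents that add atoms: none
Why: Catalytic hydrogenolysis cleaves the two benzyl ethers and the benzyl ester under neutral conditions in a non-nucleophilic solvent and leaves the aliphatic ketone, the aryl ester and the methyl ether intact.

Compound list
1 | 3-fluoro-5-methoxyphenol | COc1cc(O)cc(F)c1 | starting material
2 | (3-fluoro-5-methoxyphenoxy)tri(propan-2-yl)silane | COc1cc(F)cc(O[Si](C(C)C)(C(C)C)C(C)C)c1 | intermediate
3 | 1-chloroheptane | CCCCCCCCl | starting material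
4 | heptyllithium | [Li]CCCCCCC | intermediate
5 | carbon dioxide | O=C=O | starting material
6 | [2-fluoro-6-methoxy-4-{[tri(propan-2-yl)silyl]oxy}phenyl]lithium | COc1cc(O[Si](C(C)C)(C(C)C)C(C)C)cc(F)c1[Li] | intermediate
7 | 3-methoxy-5-{[tri(propan-2-yl)silyl]oxy}benzyne (1,2-didehydro-3-methoxy-5-silyloxybenzene) | COC1=CC(O[Si](C(C)C)(C(C)C)C(C)C)=CC#C1 | intermediate
8 | [2-heptyl-6-methoxy-4-{[tri(propan-2-yl)silyl]oxy}phenyl]lithium | CCCCCCCc1cc(O[Si](C(C)C)(C(C)C)C(C)C)cc(OC)c1[Li] | intermediate
9 | lithium 2-heptyl-6-methoxy-4-{[tri(propan-2-yl)silyl]oxy}benzoate | CCCCCCCc1cc(O[Si](C(C)C)(C(C)C)C(C)C)cc(OC)c1C(=O)[O-].[Li+] | intermediate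
10 | 2-heptyl-6-methoxy-4-{[tri(propan-2-yl)silyl]oxy}benzoic acid | CCCCCCCc1cc(O[Si](C(C)C)(C(C)C)C(C)C)cc(OC)c1C(=O)O | intermediate
11 | benzyl 2-heptyl-6-methoxy-4-{[tri(propan-2-yl)silyl]oxy}benzoate | CCCCCCCc1cc(O[Si](C(C)C)(C(C)C)C(C)C)cc(OC)c1C(=O)OCc1ccccc1 | intermediate
12 | benzyl 2-heptyl-4-hydroxy-6-methoxybenzoate | CCCCCCCc1cc(O)cc(OC)c1C(=O)OCc1ccccc1 | intermediate
13 | (3,5-dihydroxyphenyl)acetic acid | OC(=O)Cc1cc(O)cc(O)c1 | starting material
14 | benzyl [3,5-bis(benzyloxy)phenyl]acetate | O=C(Cc1cc(OCc2ccccc2)cc(OCc2ccccc2)c1)OCc1ccccc1 | intermediate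
15 | benzyl [3,5-bis(benzyloxy)-2-bromophenyl]acetate | O=C(Cc1cc(OCc2ccccc2)cc(OCc2ccccc2)c1Br)OCc1ccccc1 | intermediate
16 | 2-[3,5-bis(benzyloxy)-2-bromophenyl]-N-methoxy-N-methylacetamide | CON(C)C(=O)Cc1cc(OCc2ccccc2)cc(OCc2ccccc2)c1Br | intermediate
17 | bromomagnesium 1-[3,5-bis(benzyloxy)-2-bromophenyl]-2-[methoxy(methyl)amino]nonan-2-olate | CCCCCCCC(O[Mg]Br)(Cc1cc(OCc2ccccc2)cc(OCc2ccccc2)c1Br)N(C)OC | intermediate
18 | 1-[3,5-bis(benzyloxy)-2-bromophenyl]nonan-2-one | CCCCCCCC(=O)Cc1cc(OCc2ccccc2)cc(OCc2ccccc2)c1Br | intermediate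
19 | 2-{[3,5-bis(benzyloxy)-2-bromophenyl]methyl}-2-heptyl-1,3-dioxolane | CCCCCCCC1(Cc2cc(OCc3ccccc3)cc(OCc3ccccc3)c2Br)OCCO1 | intermediate
20 | {2,4-bis(benzyloxy)-6-[(2-heptyl-1,3-dioxolan-2-yl)methyl]phenyl}lithium | CCCCCCCC1(Cc2cc(OCc3ccccc3)cc(OCc3ccccc3)c2[Li])OCCO1 | intermediate
21 | lithium 2,4-bis(benzyloxy)-6-[(2-heptyl-1,3-dioxolan-2-yl)methyl]benzoate | CCCCCCCC1(Cc2cc(OCc3ccccc3)cc(OCc3ccccc3)c2C(=O)[O-])OCCO1.[Li+] | intermediate
22 | 2,4-bis(benzyloxy)-6-[(2-heptyl-1,3-dioxolan-2-yl)methyl]benzoic acid | CCCCCCCC1(Cc2cc(OCc3ccccc3)cc(OCc3ccccc3)c2C(=O)O)OCCO1 | intermediate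
23 | 2,4-bis(benzyloxy)-6-[(2-heptyl-1,3-dioxolan-2-yl)methyl]benzoyl chloride | CCCCCCCC1(Cc2cc(OCc3ccccc3)cc(OCc3ccccc3)c2C(=O)Cl)OCCO1 | intermediate
24 | benzyl 4-({2,4-bis(benzyloxy)-6-[(2-heptyl-1,3-dioxolan-2-yl)methyl]benzoyl}oxy)-2-heptyl-6-methoxybenzoate | CCCCCCCC1(Cc2cc(OCc3ccccc3)cc(OCc3ccccc3)c2C(=O)Oc2cc(CCCCCCC)c(C(=O)OCc3ccccc3)c(OC)c2)OCCO1 | intermediate
25 | benzyl 4-{[2,4-bis(benzyloxy)-6-(2-oxononyl)benzoyl]oxy}-2-heptyl-6-methoxybenzoate | CCCCCCCC(=O)Cc1cc(OCc2ccccc2)cc(OCc2ccccc2)c1C(=O)Oc1cc(CCCCCCC)c(C(=O)OCc2ccccc2)c(OC)c1 | intermediate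
26 | 4-{[2,4-dihydroxy-6-(2-oxononyl)benzoyl]oxy}-2-heptyl-6-methoxybenzoic acid | CCCCCCCC(=O)Cc1cc(O)cc(O)c1C(=O)Oc1cc(CCCCCCC)c(C(=O)O)c(OC)c1 | target

Total step count: 14 steps.
Longest linear sequence: 9 steps (steps 6 to 14, from (3,5-dihydroxyphenyl)acetic acid 13). The ring B branch contributes steps 1, 3, 4 and 5, and step 2 prepares the organolithium.

Steps most likely to fail

Step 3. The aryllithiums 6 and 8 may add to the aryne in competition with heptyllithium, consuming it as biaryls and oligomers. A minor metalation next to the silyl ether would also send material through the isomeric aryne. The fallback avoids a free aryne. It sets out from 2: lithiation with s-BuLi in THF at −78 °C gives the same aryllithium 6, which is carboxylated with CO2 at −78 °C, before it can lose LiF, to give 2-fluoro-6-methoxy-4-{[tri(propan-2-yl)silyl]oxy}benzoic acid F1. Treating F1 with an excess of heptylmagnesium bromide in THF (0 °C to reflux) should replace fluorine by heptyl through carboxylate-directed nucleophilic aromatic substitution (addition–elimination, with fluoride a better leaving group than methoxide). Acidic work-up returns the route to 10.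

Step 12. Acylation of the phenol by an acyl chloride hindered on both flanks may be slow, and meanwhile the neighbouring dioxolane oxygen may attack the acyl chloride, opening the ketal and lactonising the material. The fallback uses an acid-stable ketone mask so that the classical depside condensation with trifluoroacetic anhydride can be applied. It sets out from ketone 18.
- Propane-1,3-dithiol with BF3·OEt2 (cat.) in CH2Cl2 at 0 °C gives 2-{[3,5-bis(benzyloxy)-2-bromophenyl]methyl}-2-heptyl-1,3-dithiane F2.
- n-BuLi in THF at −78 °C gives {2,4-bis(benzyloxy)-6-[(2-heptyl-1,3-dithian-2-yl)methyl]phenyl}lithium F3, and CO2 followed by acidification gives 2,4-bis(benzyloxy)-6-[(2-heptyl-1,3-dithian-2-yl)methyl]benzoic acid F4.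
- Trifluoroacetic anhydride in toluene at rt converts F4 into 2,4-bis(benzyloxy)-6-[(2-heptyl-1,3-dithian-2-yl)methyl]benzoic trifluoroacetic anhydride F5, which acylates phenol 12 in the same flask to give benzyl 4-({2,4-bis(benzyloxy)-6-[(2-heptyl-1,3-dithian-2-yl)methyl]benzoyl}oxy)-2-heptyl-6-methoxybenzoate F6.
- Alkylative hydrolysis of the dithiane (MeI, CaCO3, MeCN–H2O, 45 °C) returns the route to 25.

Step 13. The acid that opens the dioxolane may also let the freed ketone, as its enol or hemiketal, attack the adjacent aryl ester; this would expel the ring B phenol and form an isocoumarin. The fallback releases the ketone by oxidation under buffered, non-acidic conditions. It sets out from ketone 18.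
- Wittig methylenation (Ph3PCH3Br, KOt-Bu, THF, 0 °C to rt) gives 1,5-bis(benzyloxy)-2-bromo-3-(2-methylidenenonyl)benzene F7.
- n-BuLi in THF at −78 °C gives [2,4-bis(benzyloxy)-6-(2-methylidenenonyl)phenyl]lithium F8, and CO2 followed by acidification gives 2,4-bis(benzyloxy)-6-(2-methylidenenonyl)benzoic acid F9.
- 1-Chloro-N,N,2-trimethylprop-1-en-1-amine in CH2Cl2 gives 2,4-bis(benzyloxy)-6-(2-methylidenenonyl)benzoyl chloride F10, which acylates phenol 12 (Et3N, 4-(dimethylamino)pyridine) to give benzyl 4-{[2,4-bis(benzyloxy)-6-(2-methylidenenonyl)benzoyl]oxy}-2-heptyl-6-methoxybenzoate F11.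
- Oxidative cleavage of the 1,1-disubstituted alkene (OsO4 cat., NaIO4, 2,6-lutidine, dioxane–H2O, rt) returns the route to 25.

Further compounds
F1 | step 3 | 2-fluoro-6-methoxy-4-{[tri(propan-2-yl)silyl]oxy}benzoic acid | COc1cc(O[Si](C(C)C)(C(C)C)C(C)C)cc(F)c1C(=O)O
F2 | step 12 | 2-{[3,5-bis(benzyloxy)-2-bromophenyl]methyl}-2-heptyl-1,3-dithiane | CCCCCCCC1(Cc2cc(OCc3ccccc3)cc(OCc3ccccc3)c2Br)SCCCS1
F3 | step 12 | {2,4-bis(benzyloxy)-6-[(2-heptyl-1,3-dithian-2-yl)methyl]phenyl}lithium | CCCCCCCC1(Cc2cc(OCc3ccccc3)cc(OCc3ccccc3)c2[Li])SCCCS1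
F4 | step 12 | 2,4-bis(benzyloxy)-6-[(2-heptyl-1,3-dithian-2-yl)methyl]benzoic acid | CCCCCCCC1(Cc2cc(OCc3ccccc3)cc(OCc3ccccc3)c2C(=O)O)SCCCS1
F5 | step 12 | 2,4-bis(benzyloxy)-6-[(2-heptyl-1,3-dithian-2-yl)methyl]benzoic trifluoroacetic anhydride | CCCCCCCC1(Cc2cc(OCc3ccccc3)cc(OCc3ccccc3)c2C(=O)OC(=O)C(F)(F)F)SCCCS1
F6 | step 12 | benzyl 4-({2,4-bis(benzyloxy)-6-[(2-heptyl-1,3-dithian-2-yl)methyl]benzoyl}oxy)-2-heptyl-6-methoxybenzoate | CCCCCCCC1(Cc2cc(OCc3ccccc3)cc(OCc3ccccc3)c2C(=O)Oc2cc(CCCCCCC)c(C(=O)OCc3ccccc3)c(OC)c2)SCCCS1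
F7 | step 13 | 1,5-bis(benzyloxy)-2-bromo-3-(2-methylidenenonyl)benzene | CCCCCCCC(=C)Cc1cc(OCc2ccccc2)cc(OCc2ccccc2)c1Br
F8 | step 13 | [2,4-bis(benzyloxy)-6-(2-methylidenenonyl)phenyl]lithium | CCCCCCCC(=C)Cc1cc(OCc2ccccc2)cc(OCc2ccccc2)c1[Li]
F9 | step 13 | 2,4-bis(benzyloxy)-6-(2-methylidenenonyl)benzoic acid | CCCCCCCC(=C)Cc1cc(OCc2ccccc2)cc(OCc2ccccc2)c1C(=O)O
F10 | step 13 | 2,4-bis(benzyloxy)-6-(2-methylidenenonyl)benzoyl chloride | CCCCCCCC(=C)Cc1cc(OCc2ccccc2)cc(OCc2ccccc2)c1C(=O)Cl
F11 | step 13 | benzyl 4-{[2,4-bis(benzyloxy)-6-(2-methylidenenonyl)benzoyl]oxy}-2-heptyl-6-methoxybenzoate | CCCCCCCC(=C)Cc1cc(OCc2ccccc2)cc(OCc2ccccc2)c1C(=O)Oc1cc(CCCCCCC)c(C(=O)OCc2ccccc2)c(OC)c1
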